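**Numbering used throughout.** Ring atoms: C1 is the quaternary carbinol carbon, C2 and C5 carry the acetoxy groups, C3=C4 is the alkene. Compounds: 1 1-dodecyne; 2 acetic acid; 3 dodec-1-en-2-yl acetate; 4 maleic anhydride; 5 open-chain diketo acid (not isolated); 6 2-undecanoylcyclopent-4-ene-1,3-dione; 7 2-hydroxy-2-undecanoylcyclopent-4-ene-1,3-dione; 8 mono-reduced hydroxy enone (not isolated); 9 triol; 10 monoacetate (not isolated); 11 target.

## Analysis of the target

Target 11 is a single carbocycle, a cyclopentene in which C1 is fully substituted (free tertiary hydroxyl and an eleven-carbon acyl chain), C2 and C5 are secondary allylic carbons carrying acetoxy groups, and C3=C4 is a cis-disubstituted alkene. The two acetoxy groups are cis to each other and to the undecanoyl group, and trans to the C1 hydroxyl. C2 and C5 are mirror-related (S and R), C1 is pseudoasymmetric, and a mirror plane runs through C1 and the midpoint of C3=C4, so the compound is meso and only relative configuration has to be set. The sensitive groups are the tertiary α-ketol (α-ketol rearrangement, and retro-Claisen loss of the chain at the tricarbonyl stage), the two ring oxygens β to the side-chain ketone (retro-aldol opening while they are free hydroxyls; β-elimination is excluded because C1 has no hydrogen) and the allylic esters (ionisation, allylic transposition). The difficulty is concentrated at C1, a congested carbon with four different functional substituents, flanked by two stereocentres whose oxygens must both be trans to its hydroxyl. In addition, three carbonyl-level carbons attached to C1 must end at different oxidation levels, and only two of three hydroxyls are acylated. The plan rests on the local symmetry of the ring: C1 is bonded to both C2 and C5, these are equivalent and joined through C3=C4, so C2–C3=C4–C5 is a cis-butenedioyl unit in reduced form, clamped by one carbon that already carries the undecanoyl group. This maps the ring onto maleic anhydride 4 and the nucleophilic CH2 terminus of enol acetate 3, joined twice at C1.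

## Retrosynthetic reasoning

**11 to 9.** The two ester C–O bonds are cut first, because acetylation can safely be left to the end. In triol 9 the two secondary allylic hydroxyls are far more reactive towards acylation than the C1 hydroxyl, which is tertiary, hindered on all sides and hydrogen-bonded to the ketone. The forward step must acylate twice (through monoacetate 10) without touching C1–OH and without a base strong enough to start retro-aldol opening.

**9 to 7.** Next the C2–H and C5–H bonds are cut, taking both carbinol carbons back to carbonyls in the symmetrical hydroxy triketone 7. This gives both stereocentres from one reagent in one flask (by way of hydroxy enone 8) and returns a precursor with a mirror plane and no stereocentre. The forward reduction must add hydride 1,2 rather than 1,4 to an enedione, on the face of the C1 hydroxyl at both carbonyls, and spare the more hindered side-chain ketone.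

**7 to 6.** The C1–O bond is cut next. Without the hydroxyl, C1 is the central carbon of a β-tricarbonyl system, and 6 exists as a chelated enol with a nucleophilic C1, so the oxygen can come from an electrophilic oxygen-atom donor under neutral conditions. The order is forced: a hydride reagent would only deprotonate the acidic enol 6 and its carbonyls would be protected as the enolate. Hydroxylation removes the acidic hydrogen and frees the ring carbonyls for reduction.

**6 to 3 and 4.** The ring is opened by cutting both bonds from C1, C1–C2 and C1–C5. This is the one disconnection that uses the symmetry fully: a single carbon acts as nucleophile twice (the CH2 terminus of 3, then the central carbon of the open diketo acid 5), and 4 supplies both electrophilic carbons, the alkene and its cis geometry. A cut at C2–C3 or C4–C5 would break up the ready-made four-carbon unit and leave C1 to be assembled separately. The forward reaction must acylate the same carbon twice, on carbon and not on oxygen, and close a five-membered ring.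

**3 to 1 and 2.** Finally the enol ester C–O bond of 3 is cut, back to 1 and 2. The alkyne is preferred to the corresponding methyl ketone because addition of a carboxylic acid to a terminal alkyne fixes the double bond at the chain terminus, whereas enol acetylation of the ketone would favour the internal isomer. The position of that double bond decides which carbon is acylated in the ring-forming step.

## Alternatives that were turned down

**Alternative 1:** The ring is cut at C2–C3 and C4–C5, giving a three-carbon ketone unit (C2–C1–C5) as the cyclic acetal 2,2-dimethyl-1,3-dioxan-5-one A1 and a two-carbon dialdehyde (C3–C4), glyoxal A2. In the forward direction an amine-catalysed double aldol addition would join both α-carbons of A1 to the two carbonyls of A2 and close the cyclopentanone as the bridged acetal 6,7-dihydroxy-3,3-dimethyl-2,4-dioxabicyclo[3.2.1]octan-8-one A3.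
- For it: the acetal bridge holds the C2 and C5 oxygens cis by construction, without any reduction, and the C1 carbinol would come from a carbonyl addition rather than an enol oxidation. On the cis relationship of the ring oxygens this plan is stronger than the chosen one.
- Against it: the C3/C4 diol must afterwards be removed to make the alkene, the undecanoyl group has to enter as an acyl anion equivalent and be unmasked, and the acetal has to be exchanged for acetates. That is eight or more steps.
- Against it: the carbon nucleophile must add to a bridging ketone flanked by two oxygenated bridgeheads from the acetal side to match the target. That facial outcome depends on the chair or boat preference of the dioxane bridge and on the orientation of the diol on the two-carbon bridge, and cannot be predicted with confidence.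
- Against it: the second aldol has to close a strained bicycle against a reversible first addition.
- Comparison: the chosen route gives up the built-in cis relationship but reaches the complete carbon skeleton, acyl chain included, in two steps from bulk chemicals.

**Alternative 2:** Here the C2–O and C5–O bonds are cut together, tracing the cis-dioxygenation to a peroxide bridge across the ring diene of 6-decylfulvene A4. Sensitised photooxygenation at low temperature would add oxygen [4+2] and give the endoperoxide 7-undecylidene-2,3-dioxabicyclo[2.2.1]hept-5-ene A5. O–O reduction would lead to cis-2-undecylidenecyclopent-4-ene-1,3-diol A6; after acetylation the exocyclic alkene would be dihydroxylated anti to the two acetoxy groups and the side-chain carbinol oxidised to the ketone.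
- For it: the cis relationship follows from the mechanism of the cycloaddition, and the C1 configuration from approach anti to two cis substituents. Both stereochemical arguments are stronger than those of the chosen route, which relies on face selectivity in a hydride reduction.
- Against it: A5 is a strained bicyclic peroxide with doubly allylic C–O bonds, a type that isomerises or fragments on warming, so it would have to be reduced cold in the same flask.
- Against it: A4 offers allylic C–H bonds for a competing ene reaction and is a cross-conjugated triene prone to dimerisation, and A6 is a doubly allylic diol that ionises easily.
- Against it: two alkenes must be told apart in the dihydroxylation and a final oxidation is needed, about six steps in all.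
- Comparison: the chosen route is no longer (five steps), needs no photochemical or peroxide step, and passes through robust intermediates. It accepts in exchange that its stereochemical risk sits in one reduction.

**Alternative 3:** The C1–C5 bond is cut in the aldol sense and the five-membered ring traced to the six-membered hemiacetal 6-hydroxy-2-[1-(tert-butyldimethylsilyloxy)undecyl]-2H-pyran-3(6H)-one A7, the Achmatowicz product of a furyl carbinol. A mild amine base would open A7 to a (Z)-4-oxo-enal; its α-hydroxy ketone enolises to an enediol whose carbon attacks the aldehyde, giving trans-4,5-dihydroxy-5-[1-(tert-butyldimethylsilyloxy)undecyl]cyclopent-2-en-1-one A8.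
- For it: the side-chain carbonyl is masked as a silyl ether while the ring carbonyl is reduced, so the chemoselectivity question of the chosen route does not arise. On that point this plan is stronger.
- For it: one ring oxygen is set trans to the tertiary hydroxyl in the ring-forming step, leaving a single hydride addition.
- Against it: the symmetry is ignored. C2 and C5 are made by two different reactions, and an extra side-chain stereocentre is created, carried and then destroyed.
- Against it: furan addition, protection, ring expansion, ring contraction, reduction, acetylation, desilylation and oxidation come to eight or nine steps.
- Against it: the remaining ketone reduction raises the same facial question as the chosen route, and a 4-hydroxycyclopentenone is open to dehydration and retro-aldol reaction under the basic conditions of its formation.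
- Comparison: the chosen route needs about half the steps and forms the quaternary carbon and the ring together; its price is a chemoselective reduction in the presence of a free side-chain ketone.

Key step: step 2

Remark on the chemistry: the target is a meso compound, so the stereodescriptors define relative configuration only; every intermediate is achiral or racemic and no enantioselective step is planned.

## Route

**Step 1**
Reactants: 1 1-dodecyne; 2 acetic acid
Product: 3 dodec-1-en-2-yl acetate
Conditions: Hg(OAc)2 (cat.), BF3·OEt2 (cat.), AcOH (excess, dry), rt
Reagents that add atoms: none
Why: Markovnikov hydroacyloxylation of a terminal alkyne: divalent mercury activates the triple bond, acetic acid adds to the internal carbon and protodemercuration releases the 1,1-disubstituted enol acetate with the double bond fixed at the chain terminus; the medium is kept dry so that hydration to the methyl ketone does not compete, and no stereocentre is formed.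

**Step 2**
Reactants: 3 dodec-1-en-2-yl acetate; 4 maleic anhydride
Product: 6 2-undecanoylcyclopent-4-ene-1,3-dione, via diketo acid 5 (not isolated)
Conditions: AlCl3 (2.2 equiv), ClCH2CH2Cl, rt then reflux; then ice, aq. HCl
Reagents that add atoms: none
Why: AlCl3 opens 4 to an acylium (acyl chloride–aluminate) carboxylate, which is attacked by the CH2 terminus of 3 in an aliphatic Friedel–Crafts acylation that forms C1–C2. The acetoxy-stabilised cation then loses its acetyl group, leaving the aluminium chelate of diketo acid 5. The chelated β-diketone reacts through its enol towards the side-chain carbonyl with the second, aluminium-activated carboxyl in an intramolecular Claisen-type C-acylation that forms C1–C5; this closure is 5-(enolexo)-exo-trig and is made easy by the cis geometry inherited from 4. The closest known reaction type is the AlCl3-mediated condensation of succinic or maleic anhydride with isopropenyl acetate to 2-acetylcyclopentane-1,3-dione and its 4-ene analogue; here only the alkyl residue of the enol acetate is longer. No stereocentre is formed and the product is a chelated exocyclic enol. The selectivity needed is that both acylations take place at the same terminal carbon and on carbon rather than oxygen: the first is secured by the regiodefined 1,1-disubstituted enol acetate, the second by aluminium chelation of the diketone, which leaves the central carbon as the only nucleophilic site within reach of the carboxyl. More than two equivalents of AlCl3 are used because the product stays bound as a chelate, which also protects it from further acylation or conjugate addition until the acidic work-up.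

**Step 3**
Reactants: 6 2-undecanoylcyclopent-4-ene-1,3-dione
Product: 7 2-hydroxy-2-undecanoylcyclopent-4-ene-1,3-dione
Conditions: dimethyldioxirane (1.1 equiv, dried acetone solution), CH2Cl2, −20 °C to 0 °C; evaporate
Reagents that add atoms: dimethyldioxirane, CC1(C)OO1
Why: Electrophilic α-hydroxylation of an enolised β-dicarbonyl compound by a dioxirane: oxygen is transferred to the enol double bond at C1 and the labile epoxide collapses to the tertiary alcohol, while the electron-poor C3=C4 bond reacts far more slowly. The reagent is neutral and its by-product volatile, so the electrophilic triketone is obtained by evaporation without contact with water or base; C1 carries two identical ring arms, so no stereocentre arises.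

**Step 4**
Reactants: 7 2-hydroxy-2-undecanoylcyclopent-4-ene-1,3-dione
Product: 9 1-[(1r,2R,5S)-1,2,5-trihydroxycyclopent-3-en-1-yl]undecan-1-one, via hydroxy enone 8 (not isolated)
Conditions: NaBH4 (1.1 equiv), CeCl3·7H2O (2 equiv), MeOH, −78 °C; sat. aq. NH4Cl
Reagents that add atoms: none
Why: Luche reduction: CeCl3 in methanol converts borohydride into hard methoxyborohydrides that add 1,2 to each ring carbonyl in turn (through 8) instead of 1,4 to the enedione. Hydride should enter both times from the face of the small C1 hydroxyl, anti to the undecanoyl group and possibly assisted by a borate formed at that hydroxyl, which places both new hydroxyls cis to the chain and trans to C1–OH and so sets C2 and C5 in the meso arrangement. The ring carbonyls, exposed in the planar five-membered ring, should react faster than the side-chain ketone, which is flanked by the quaternary carbon and the alkyl chain; low temperature and a small excess of hydride limit over-reduction and methanolysis of the triketone.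

**Step 5**
Reactants: 9 1-[(1r,2R,5S)-1,2,5-trihydroxycyclopent-3-en-1-yl]undecan-1-one
Product: 11 (1R,2r,3S)-2-hydroxy-2-undecanoylcyclopent-4-ene-1,3-diyl diacetate, via monoacetate 10 (not isolated)
Conditions: Ac2O (2.5 equiv), pyridine, DMAP (cat.), CH2Cl2, 0 °C
Reagents that add atoms: acetic anhydride, CC(=O)OC(C)=O
Why: O-Acetylation under nucleophilic catalysis: the two secondary allylic hydroxyls are esterified (through 10), while the tertiary C1 hydroxyl, hindered on all sides and hydrogen-bonded to the ketone, stays free. Only O–H bonds are broken, so the configuration at C2 and C5 is retained, and C1 has no hydrogen, so β-elimination of acetate cannot occur.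

## Compound list

1 | 1-dodecyne | CCCCCCCCCCC#C | starting material
2 | acetic acid | CC(=O)O | starting material
3 | dodec-1-en-2-yl acetate | CCCCCCCCCCC(=C)OC(C)=O | intermediate
4 | maleic anhydride | O=C1OC(=O)C=C1 | starting material
5 | (Z)-4,6-dioxohexadec-2-enoic acid (aluminium-bound in the flask, not isolated) | CCCCCCCCCCC(=O)CC(=O)/C=C\C(=O)O | intermediate
6 | 2-undecanoylcyclopent-4-ene-1,3-dione (triketo form drawn; exists as the chelated exocyclic enol; no stereocentre) | CCCCCCCCCCC(=O)C1C(=O)C=CC1=O | intermediate
7 | 2-hydroxy-2-undecanoylcyclopent-4-ene-1,3-dione (achiral) | CCCCCCCCCCC(=O)C1(O)C(=O)C=CC1=O | intermediate
8 | rac-(4S,5S)-4,5-dihydroxy-5-undecanoylcyclopent-2-en-1-one (4-OH cis to the undecanoyl group, trans to 5-OH; not isolated) | CCCCCCCCCCC(=O)[C@@]1(O)[C@@H](O)C=CC1=O | intermediate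
9 | 1-[(1r,2R,5S)-1,2,5-trihydroxycyclopent-3-en-1-yl]undecan-1-one (meso; secondary hydroxyls cis to each other and to the undecanoyl group, trans to the tertiary hydroxyl) | CCCCCCCCCCC(=O)[C@@]1(O)[C@@H](O)C=C[C@H]1O | intermediate
10 | rac-(1S,4R,5S)-4,5-dihydroxy-5-undecanoylcyclopent-2-en-1-yl acetate (same relative configuration as 9; not isolated) | CCCCCCCCCCC(=O)[C@@]1(O)[C@@H](OC(C)=O)C=C[C@H]1O | intermediate
11 | (1R,2r,3S)-2-hydroxy-2-undecanoylcyclopent-4-ene-1,3-diyl diacetate (meso; acetoxy groups cis to each other and to the undecanoyl group, trans to the hydroxyl) | CCCCCCCCCCC(=O)[C@@]1(O)[C@@H](OC(C)=O)C=C[C@H]1OC(C)=O | target

## Step count and least certain steps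

Total: 5 steps. Longest linear sequence: 5 steps (1 to 3 to 6 to 7 to 9 to 11); maleic anhydride 4 enters at step 2.

**Step 2 (key step).** The most likely failure is diversion of the enol acetate before double C-acylation: acid-promoted migration of its double bond into the chain (so that an internal carbon is acylated), or cationic oligomerisation of the electron-rich alkene. A second failure is isomerisation of the cis-enedioyl intermediate to the trans form, which cannot close.

The fallback abandons the one-pot Lewis-acid annulation and forms the same two bonds in separate, base-mediated operations of known type. It sets out from maleic anhydride 4. Wittig olefination of one anhydride carbonyl with the stabilised ylide 1-(triphenyl-λ5-phosphanylidene)dodecan-2-one F1 (CHCl3 or toluene, rt) should give the ylidenebutenolide 5-(2-oxododecylidene)furan-2(5H)-one F2, which already holds the C1–C2 bond. NaOMe in MeOH then opens the enol lactone, and the liberated diketone enolate recloses by Claisen condensation onto the new methyl ester (C1–C5). Acidification brings the route back at 6.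

**Step 4.** The most likely failure is incomplete or inverted face selectivity in the two hydride additions. The two C1 substituents differ only modestly in size, and a polar preference for attack anti to the C1–O bond works against the steric and delivery effects invoked. A second concern is hydride addition to the side-chain ketone, which is limited only by rate differences.

The fallback applies if hydride comes mainly from the undecanoyl face, and then turns that outcome into the route instead of fighting it. It sets out from 7: the same Luche reduction would then give the all-cis meso triol 1-[(1s,2R,5S)-1,2,5-trihydroxycyclopent-3-en-1-yl]undecan-1-one F3. In place of a retentive acetylation, F3 is treated with PPh3, diisopropyl azodicarboxylate and acetic acid 2 (THF, 0 °C) in a double Mitsunobu esterification. This inverts C2 and C5 while installing both acetates, and the tertiary hydroxyl cannot be displaced, so the sequence returns at 11. It does not rescue a mixture of faces.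

**Step 3.** The most likely failure is slow oxygen transfer to the strongly hydrogen-bonded, electron-poor enol, with epoxidation of the C3=C4 bond or cleavage of the product by adventitious water taking over when the reaction is forced.

The fallback changes both the reacting species and the oxidant class. It sets out from 6, which is converted into its enolate with Et3N in CH2Cl2 at 0 °C and oxidised with 2-(phenylsulfonyl)-3-phenyloxaziridine. The anion is a far better nucleophile than the neutral enol, and the oxaziridine does not epoxidise electron-poor alkenes. A mild acidic work-up returns the route at 7; no compound beyond those of the route is made (F0).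

## Further compounds

F1 | step 2 | 1-(triphenyl-λ5-phosphanylidene)dodecan-2-one | CCCCCCCCCCC(=O)C=P(c1ccccc1)(c1ccccc1)c1ccccc1
F2 | step 2 | 5-(2-oxododecylidene)furan-2(5H)-one (E/Z mixture, geometry immaterial) | CCCCCCCCCCC(=O)C=C1C=CC(=O)O1
F3 | step 4 | 1-[(1s,2R,5S)-1,2,5-trihydroxycyclopent-3-en-1-yl]undecan-1-one (meso; all three hydroxyls cis) | CCCCCCCCCCC(=O)[C@]1(O)[C@@H](O)C=C[C@H]1O
F0 | step 3 | none | none
A1 | alternative 1 | 2,2-dimethyl-1,3-dioxan-5-one | CC1(C)OCC(=O)CO1
A2 | alternative 1 | glyoxal | O=CC=O
A3 | alternative 1 | 6,7-dihydroxy-3,3-dimethyl-2,4-dioxabicyclo[3.2.1]octan-8-one (cis-diol drawn) | O=C1[C@H]2OC(C)(C)O[C@@H]1[C@@H](O)[C@H]2O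
A4 | alternative 2 | 6-decylfulvene (5-undecylidenecyclopenta-1,3-diene) | CCCCCCCCCCC=C1C=CC=C1
A5 | alternative 2 | 7-undecylidene-2,3-dioxabicyclo[2.2.1]hept-5-ene | CCCCCCCCCCC=C1[C@@H]2C=C[C@H]1OO2
A6 | alternative 2 | cis-2-undecylidenecyclopent-4-ene-1,3-diol | CCCCCCCCCCC=C1[C@@H](O)C=C[C@H]1O
A7 | alternative 3 | 6-hydroxy-2-[1-(tert-butyldimethylsilyloxy)undecyl]-2H-pyran-3(6H)-one (diastereomer mixture) | CCCCCCCCCCC(O[Si](C)(C)C(C)(C)C)C1OC(O)C=CC1=O
A8 | alternative 3 | trans-4,5-dihydroxy-5-[1-(tert-butyldimethylsilyloxy)undecyl]cyclopent-2-en-1-one (side-chain configuration immaterial) | CCCCCCCCCC[C@H](O[Si](C)(C)C(C)(C)C)[C@@]1(O)C(=O)C=C[C@H]1O
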